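**Plan**

Numbering (asbestinin): cyclohexane = C1, C10, C11 (OAc), C12 (Me), C13, C14. Oxolane = O, C2, C1, C10, C9. Oxonane = the same O plus C2–C9 (C3 quaternary, C7 ketone). Oxepane = C1, C14, C15 (Me), C16, O, C3, C2.
Cuts, in retrosynthetic order: C7 ketone to carbinol; C16–O (oxepane); C5=C6 (metathesis); C12–CH3; then C1–C10, redrawn as C1–C11; O–C9; C10–C11; finally C1–C2 and C14–C15.
Enabling feature: C11 carries oxygen and is bonded to C10. C10 belongs to both the cyclohexane and the oxolane, and the C1–C10 bond is shared by the two rings. That bond can therefore come from the C1–C11 bond of a trans-fused cyclopentane/oxane (cyclopenta[c]pyran) in which C3, C14, the C10 leaving group and C8 are all equatorial.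
Forward ring order: cyclopentane (bought), oxane (iodoetherification), one 1,2-shift that turns cyclopentane/oxane into cyclohexanone/oxolane, oxonene (metathesis), oxepane (etherification).
Stereochemistry: one catalytic event, a Sharpless kinetic resolution/epoxidation, fixes the absolute configuration of C1, C2 and C14 and sets C3. C9 and C10 follow from a chair iodoetherification and the stereospecific shift. C12, C11 and C15 follow from attack on the less hindered face of the bicycle.

Key step: step 9

Remark: 5 and 6 are racemic and their SMILES show the enantiomer that is carried on; from 7 onward the main line is a single enantiomer.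
Assumption: the carbinol carbon that becomes C7 is used racemic (11–16). Compounds 17–35 are therefore pairs of C7 epimers that converge in step 18, and their SMILES leave C7 open.

**Step 1**
Reactants: 1 pent-4-enal
Product: 2 2-methylidenepent-4-enal
Conditions: 37 % aq HCHO, pyrrolidine (10 mol %), EtCO2H (10 mol %), i-PrOH, 45 °C
Reagents that add atoms: formaldehyde, C=O
Why: Amine-catalysed Mannich condensation–elimination (organocatalytic alpha-methylenation of an aldehyde) places the methylidene carbon, the later C3 methyl group, next to the formyl group without touching the terminal alkene.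

**Step 2**
Reactants: 3 cyclopent-2-en-1-one; 4 isopropenylmagnesium bromide; 2 2-methylidenepent-4-enal
Product: 6 rac-(2R*,3R*)-2-[(1S*)-1-hydroxy-2-methylidenepent-4-en-1-yl]-3-(prop-1-en-2-yl)cyclopentan-1-one (ring substituents trans, anti aldol), via bromomagnesium enolate 5 (not isolated)
Conditions: 4, CuI·2LiCl (10 mol %), THF, −78 °C, then 3; then 2, −78 to −40 °C; aq NH4Cl
Reagents that add atoms: none
Why: Copper-catalysed conjugate addition with aldol trapping of the regiodefined enolate (three-component coupling), in which the aldehyde is attacked anti to the new isopropenyl group (C1/C14 trans) and the cyclic E-enolate reacts through a chelated Zimmerman–Traxler chair to give the anti aldol (C1/C2), the relationship that later makes C3 equatorial on the oxane.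

**Step 3**
Reactants: 6 racemic aldol
Product: 7 (2R,3R)-2-{(S)-hydroxy[(2R)-2-(prop-2-en-1-yl)oxiran-2-yl]methyl}-3-(prop-1-en-2-yl)cyclopentan-1-one
Conditions: Ti(OiPr)4 (0.15 equiv), L-(+)-diisopropyl tartrate (0.2 equiv), t-BuOOH (0.5 equiv), 4 Å MS, CH2Cl2, −20 °C
Reagents that add atoms: tert-butyl hydroperoxide, CC(C)(C)OO
Why: Sharpless kinetic resolution, in which L-(+)-tartrate epoxidises the (S)-carbinol enantiomer much faster and gives the erythro epoxy alcohol, fixing the absolute configuration of C1, C2 and C14 and setting C3, while the isolated alkenes and the slow enantiomer (removed by chromatography) do not react.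

**Step 4**
Reactants: 8 acrolein; 9 propargyl bromide
Product: 11 rac-hex-1-en-5-yn-3-ol, via allenylzinc bromide 10 (not isolated)
Conditions: Zn dust, THF–sat. aq NH4Cl, 0 °C
Reagents that add atoms: none
Why: Zinc Barbier propargylation, in which the allenylzinc species adds 1,2 to the enal through an SE2' transition state to give the homopropargylic alcohol, whose carbinol centre (C7) is erased in step 18.

**Step 5**
Reactants: 11 rac-hex-1-en-5-yn-3-ol
Product: 12 rac-3-(benzyloxy)hex-1-en-5-yne
Conditions: NaH, BnBr, n-Bu4NI (cat.), THF, 0 °C to rt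
Reagents that add atoms: benzyl bromide, BrCc1ccccc1
Why: Williamson etherification of the alkoxide installs a protecting group that survives organolithium, iodonium, base, hydride, borane and triflate chemistry and leaves by hydrogenolysis in step 17.

**Step 6**
Reactants: 12 rac-3-(benzyloxy)hex-1-en-5-yne
Product: 14 rac-(1E)-4-(benzyloxy)-1-iodohexa-1,5-diene, via alkenylzirconocene chloride 13 (not isolated)
Conditions: Cp2Zr(H)Cl (1.1 equiv), THF, rt, dark; I2, 0 °C
Reagents that add atoms: iodine, [I][I]
Why: Hydrozirconation–iodinolysis, in which syn addition of Zr–H to the terminal alkyne (faster than to the vinyl group) places zirconium at the terminus and iodine replaces it with retention to give the E-iodide.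

**Step 7**
Reactants: 14 E-alkenyl iodide; 7 epoxy ketone
Product: 17 (1S,2R,3R)-1-[(1E)-4-(benzyloxy)hexa-1,5-dien-1-yl]-2-{(S)-hydroxy[(2R)-2-allyloxiran-2-yl]methyl}-3-isopropenylcyclopentan-1-ol (alkenyl group trans, C11 hydroxyl cis to the C1 side chain), via alkenyllithium 15 (not isolated), via alkenylcerium dichloride 16 (not isolated)
Conditions: 14 (2.4 equiv), t-BuLi (4.8 equiv), Et2O, −78 °C; CeCl3 (2.5 equiv), THF, −78 °C; 7, −78 °C; aq NH4Cl
Reagents that add atoms: none
Why: Iodine–lithium exchange with retention of geometry, transmetalation to the weakly basic organocerium reagent and 1,2-addition, in which one equivalent deprotonates the C2 hydroxyl and the next attacks the cyclopentanone anti to the adjacent C1 side chain, the oxirane being inert at −78 °C and C11 being erased again in step 9.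

**Step 8**
Reactants: 17 diol
Product: 18 iodo-oxane: oxane O/C2/C1/C11/C10/C9 trans-fused to cyclopentane C11–C14/C1; the oxiranyl carbon C3 on C2, C14 on C1, iodine on C10 and C8 on C9 all equatorial; 11-OH axial
Conditions: N-iodosuccinimide (1.1 equiv), MeCN–CH2Cl2, −20 to 0 °C, dark
Reagents that add atoms: N-iodosuccinimide, O=C1CCC(=O)N1I
Why: 6-endo iodoetherification, in which reversible iodonium formation becomes productive only at C9=C10 where the C2 hydroxyl attacks C9 in a chair transition state (5-exo attack at neopentylic C10 would give a trans-fused bicyclo[3.3.0] system), and anti addition to the E-alkene places C8 and iodine equatorial, setting C9 and the C10–I configuration.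

**Step 9**
Reactants: 18 iodo-oxane
Product: 20 cis-fused hexahydroisobenzofuran-4-one: C11 ketone, 7-isopropenyl (C14), 1-[(2R)-2-allyloxiran-2-yl] (C2) and 3-[2-(benzyloxy)but-3-enyl] (C9), both oxolane side chains on the convex face, via potassium alkoxide 19 (not isolated)
Conditions: KN(SiMe3)2 (1.05 equiv), THF, −78 to 0 °C; pH 7 buffer
Reagents that add atoms: none
Why: Deprotonation gives tertiary alkoxide 19, in which the equatorial C10–I bond of the chair oxane is antiperiplanar to the ring-fusion bond C11–C1, so the oxygen lone pair pushes C1 from C11 to C10 as iodide leaves, an anionic semipinacol rearrangement of the type known from base treatment of cis-halohydrins, from ring enlargement of 1-(1-haloalkyl)cycloalkanol salts and from pyranoside-to-furanoside contraction of vicinal hydroxy sulfonates. No exo or endo cyclisation takes place: one suprafacial 1,2-alkyl shift moves the bond shared by the two rings, so that C10 enters the carbocycle (cyclopentane to cyclohexanone, expansion by one atom) and C11 leaves the heterocycle (oxane to oxolane, contraction by one atom). C10 is the only new stereocentre and is formed with inversion, so it is dictated by the C10–I configuration from step 8, while C1 migrates with retention and C2, C9 and C14 are untouched, which converts the all-equatorial oxane into the cis-fused oxolane with C3 and C8 on the convex face. The step needs migration of C1 and not of C12, and this is secured because C12 is gauche to the C–I bond and cannot overlap with its antibonding orbital. Epoxide closure is excluded because axial O11 and equatorial iodine are gauche, elimination because no hydrogen is antiperiplanar to iodine, and participation of the likewise antiperiplanar ring oxygen should be outrun by working through the alkoxide without a Lewis acid, which also spares the C3 oxirane. The single equivalent of base is consumed as potassium iodide forms, so the new ketone should not be enolised and C10 should not epimerise.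

**Step 10**
Reactants: 20 bicyclic ketone
Product: 24 12-methylidene ketone (exocyclic enone C11(=O)–C12(=CH2)), via lithium enolate 21 (not isolated), via Mannich base 22 (not isolated), via methiodide 23 (not isolated)
Conditions: LiN(SiMe3)2, THF, −78 °C; (CH2=NMe2)I, −78 °C to rt; MeI, rt; aq NaHCO3, rt
Reagents that add atoms: N,N-dimethylmethyleneiminium iodide (Eschenmoser's salt), C=[N+](C)C.[I-]
Why: Kinetic deprotonation at the C12 methylene (C10 is tertiary and hindered), Mannich reaction, quaternisation and beta-elimination (alpha-methylenation of a ketone) add the last skeletal carbon under conditions that leave the oxirane closed.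

**Step 11**
Reactants: 24 exocyclic enone
Product: 26 (12R)-12-methyl ketone (methyl on the concave face, cis to C9 and C2), via methyl-substituted lithium enolate 25 (not isolated)
Conditions: LiBH(s-Bu)3 (1.05 equiv), THF, −78 °C; 2,6-di-tert-butyl-4-methylphenol, −78 °C; pH 7 buffer
Reagents that add atoms: none
Why: Conjugate hydride reduction of the s-cis enone followed by kinetic protonation of enolate 25, in which the bulky phenol should reach C12 from the convex face (the side of H1 and H10) because the concave face is screened by pseudoaxial C9, so that the methyl group ends up cis to C9, the isolated alkenes being inert to the borohydride.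

**Step 12**
Reactants: 26 methyl ketone
Product: 28 diol: (11R)-secondary alcohol (cis to the C12 methyl and to C9) and (3S)-tertiary alcohol C3(OH)(CH3)(allyl), via epoxy alcohol 27 (not isolated)
Conditions: LiBHEt3 (4 equiv), THF, −78 °C, then 0 °C to rt; H2O
Reagents that add atoms: none
Why: Borohydride reduction, in which hydride attacks the ketone at −78 °C from the convex face before C12 can epimerise, and on warming the same reagent opens the 2,2-disubstituted oxirane by SN2 attack at its CH2 group, unveiling the C3 methyl group and the tertiary alcohol with C3 untouched.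

**Step 13**
Reactants: 28 diol
Product: 29 11-acetate (C3 hydroxyl free)
Conditions: Ac2O, pyridine, DMAP (cat.), CH2Cl2, 0 °C to rt
Reagents that add atoms: acetic anhydride, CC(=O)OC(C)=O
Why: DMAP-catalysed acylation discriminates the secondary C11 hydroxyl from the much more hindered tertiary C3 hydroxyl.

**Step 14**
Reactants: 29 acetate triene
Product: 30 tricyclic (5Z)-oxonene (ring O, C2–C9 closed; 7-OBn, 3-OH, 14-isopropenyl)
Conditions: second-generation Grubbs catalyst (10 mol %), CH2Cl2 (1 mM), reflux
Reagents that add atoms: none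
Why: Ring-closing metathesis of the two monosubstituted alkenes, in which the cis-2,5 arrangement on the oxolane holds both chains on one face, the nine-membered ring enforces the Z-alkene and the 1,1-disubstituted isopropenyl group stays out of the catalytic cycle.

**Step 15**
Reactants: 30 oxonene
Product: 32 (15R)-primary alcohol C14–CH(CH3)–CH2OH, via B-alkyl-9-BBN adduct 31 (not isolated)
Conditions: 9-BBN (3 equiv), THF, 0 °C to rt; 3 M aq NaOAc, 30 % H2O2, 0 °C to rt
Reagents that add atoms: hydrogen peroxide, OO
Why: Hydroboration–oxidation, in which 9-BBN reacts with the terminal 1,1-disubstituted alkene far faster than with the internal Z-alkene and should attack the rotamer with H14 eclipsing C15=C16 (boron far from the ring) from the side of C13H2 rather than of the substituted C1, giving 15R, while the buffered oxidation spares the acetate.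

**Step 16**
Reactants: 32 diol
Product: 34 tetracyclic benzyl ether (oxepane closed; 5Z-alkene), via primary triflate 33 (not isolated)
Conditions: Tf2O (1.1 equiv), 2,6-lutidine (4 equiv), CH2Cl2, −78 °C to rt
Reagents that add atoms: none
Why: Selective triflation of the primary alcohol and in situ 7-exo-tet Williamson-type displacement by the C3 hydroxyl, which is held close because C2 and C15 are trans-diequatorial neighbours on the cyclohexane, no stereocentre being touched.

**Step 17**
Reactants: 34 tetracyclic benzyl ether
Product: 35 saturated C7 alcohol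
Conditions: H2 (1 atm), Pd/C (10 wt %), EtOAc–EtOH, rt
Reagents that add atoms: none
Why: Catalytic hydrogenation saturates the strained Z-alkene first and then cleaves the benzyl ether by hydrogenolysis, acetate and dialkyl ethers being inert.

**Step 18**
Reactants: 35 C7 alcohol
Product: 36 target, (1S,2S,3S,9S,10R,11R,12R,14S,15R)-configured nor-asbestinin ketone acetate
Conditions: Dess–Martin periodinane, CH2Cl2, 0 °C to rt
Reagents that add atoms: none
Why: Dess–Martin oxidation of the only free hydroxyl merges both C7 epimers into the ketone under neutral conditions that do not provoke beta-elimination of the C9 oxygen.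

**Compound list**

| No. | Name | SMILES | Role |
|---|---|---|---|
| 1 | pent-4-enal | C=CCCC=O | starting material |
| 2 | 2-methylidenepent-4-enal | C=CCC(=C)C=O | intermediate |
| 3 | cyclopent-2-en-1-one | O=C1CCC=C1 | starting material |
| 4 | isopropenylmagnesium bromide | CC(=C)[Mg]Br | starting material |
| 5 | bromomagnesium enolate of 3-isopropenylcyclopentanone (racemic) | Br[Mg]OC1=C[C@H](C(C)=C)CC1 | intermediate |
| 6 | rac-trans,anti aldol (2R*,3R*,1'S*) | O=C1CC[C@@H](C(C)=C)[C@@H]1[C@H](O)C(=C)CC=C | intermediate |
| 7 | erythro epoxy alcohol (2R,3R; carbinol S; oxirane R) | O=C1CC[C@@H](C(C)=C)[C@@H]1[C@H](O)[C@@]2(CC=C)CO2 | intermediate |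
| 8 | acrolein | C=CC=O | starting material |
| 9 | propargyl bromide | C#CCBr | starting material |
| 10 | allenylzinc bromide | C=C=C[Zn]Br | intermediate |
| 11 | rac-hex-1-en-5-yn-3-ol | C=CC(O)CC#C | intermediate |
| 12 | rac-3-(benzyloxy)hex-1-en-5-yne | C=CC(CC#C)OCc1ccccc1 | intermediate |
| 13 | (E)-alkenylzirconocene chloride (cyclopentadienyl rings drawn sigma-bonded) | Cl[Zr](/C=C/CC(C=C)OCc1ccccc1)(C2C=CC=C2)C3C=CC=C3 | intermediate |
| 14 | rac-(1E)-4-(benzyloxy)-1-iodohexa-1,5-diene | I/C=C/CC(C=C)OCc1ccccc1 | intermediate |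
| 15 | (E)-alkenyllithium | [Li]/C=C/CC(C=C)OCc1ccccc1 | intermediate |
| 16 | (E)-alkenylcerium dichloride | Cl[Ce](Cl)/C=C/CC(C=C)OCc1ccccc1 | intermediate |
| 17 | tertiary allylic alcohol/diol (1S,2R,3R) | O[C@]1(/C=C/CC(OCc2ccccc2)C=C)CC[C@@H](C(C)=C)[C@@H]1[C@H](O)[C@@]3(CC=C)CO3 | intermediate |
| 18 | all-equatorial iodo-oxane, trans-fused to the cyclopentane | O[C@]12CC[C@@H](C(C)=C)[C@@H]1[C@@H]([C@@]3(CC=C)CO3)O[C@@H](CC(OCc3ccccc3)C=C)[C@@H]2I | intermediate |
| 19 | potassium alkoxide of 18 | [K+].[O-][C@]12CC[C@@H](C(C)=C)[C@@H]1[C@@H]([C@@]3(CC=C)CO3)O[C@@H](CC(OCc3ccccc3)C=C)[C@@H]2I | intermediate |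
| 20 | cis-fused hexahydroisobenzofuran-4-one (C11 ketone) | O=C1[C@@H]2[C@H]([C@@H](CC1)C(C)=C)[C@H](O[C@H]2CC(OCc3ccccc3)C=C)[C@@]4(CC=C)CO4 | intermediate |
| 21 | kinetic lithium enolate (C11=C12) | [Li]OC1=CC[C@@H](C(C)=C)[C@@H]2[C@@H]([C@@]3(CC=C)CO3)O[C@@H](CC(OCc3ccccc3)C=C)[C@H]12 | intermediate |
| 22 | 12-(dimethylaminomethyl) ketone (C12 open) | O=C1[C@@H]2[C@H]([C@@H](CC1CN(C)C)C(C)=C)[C@H](O[C@H]2CC(OCc3ccccc3)C=C)[C@@]4(CC=C)CO4 | intermediate |
| 23 | trimethylammonium iodide of 22 | O=C1[C@@H]2[C@H]([C@@H](CC1C[N+](C)(C)C)C(C)=C)[C@H](O[C@H]2CC(OCc3ccccc3)C=C)[C@@]4(CC=C)CO4.[I-] | intermediate |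
| 24 | 12-methylidene ketone | O=C1[C@@H]2[C@H]([C@@H](CC1=C)C(C)=C)[C@H](O[C@H]2CC(OCc3ccccc3)C=C)[C@@]4(CC=C)CO4 | intermediate |
| 25 | lithium enolate C11(OLi)=C12(CH3) | [Li]OC1=C(C)C[C@@H](C(C)=C)[C@@H]2[C@@H]([C@@]3(CC=C)CO3)O[C@@H](CC(OCc3ccccc3)C=C)[C@H]12 | intermediate |
| 26 | (12R)-methyl ketone | O=C1[C@@H]2[C@H]([C@@H](C[C@H]1C)C(C)=C)[C@H](O[C@H]2CC(OCc3ccccc3)C=C)[C@@]4(CC=C)CO4 | intermediate |
| 27 | (11R,12R)-epoxy alcohol (present as its lithium alkoxide) | O[C@H]1[C@@H]2[C@H]([C@@H](C[C@H]1C)C(C)=C)[C@H](O[C@H]2CC(OCc3ccccc3)C=C)[C@@]4(CC=C)CO4 | intermediate |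
| 28 | C11/C3 diol | O[C@H]1[C@@H]2[C@H]([C@@H](C[C@H]1C)C(C)=C)[C@H](O[C@H]2CC(OCc3ccccc3)C=C)[C@@](C)(O)CC=C | intermediate |
| 29 | 11-acetate | CC(=O)O[C@H]1[C@@H]2[C@H]([C@@H](C[C@H]1C)C(C)=C)[C@H](O[C@H]2CC(OCc3ccccc3)C=C)[C@@](C)(O)CC=C | intermediate |
| 30 | tricyclic (5Z)-oxonene | CC(=O)O[C@H]1[C@@H]2[C@H]([C@@H](C[C@H]1C)C(C)=C)[C@@H]3O[C@H]2CC(OCc4ccccc4)/C=C\C[C@]3(C)O | intermediate |
| 31 | B-alkyl-9-BBN adduct (15S) | CC(=O)O[C@H]1[C@@H]2[C@H]([C@@H](C[C@H]1C)[C@@H](C)CB5C6CCCC5CCC6)[C@@H]3O[C@H]2CC(OCc4ccccc4)/C=C\C[C@]3(C)O | intermediate |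
| 32 | (15R)-primary alcohol | CC(=O)O[C@H]1[C@@H]2[C@H]([C@@H](C[C@H]1C)[C@@H](C)CO)[C@@H]3O[C@H]2CC(OCc4ccccc4)/C=C\C[C@]3(C)O | intermediate |
| 33 | primary triflate | CC(=O)O[C@H]1[C@@H]2[C@H]([C@@H](C[C@H]1C)[C@@H](C)COS(=O)(=O)C(F)(F)F)[C@@H]3O[C@H]2CC(OCc4ccccc4)/C=C\C[C@]3(C)O | intermediate |
| 34 | tetracyclic benzyl ether | CC(=O)O[C@H]1[C@@H]2[C@@H]3[C@@H](C[C@H]1C)[C@@H](C)CO[C@@]1(C)C/C=C\C(OCc4ccccc4)C[C@@H]2O[C@@H]31 | intermediate |
| 35 | saturated C7 alcohol | CC(=O)O[C@H]1[C@@H]2[C@@H]3[C@@H](C[C@H]1C)[C@@H](C)CO[C@@]1(C)CCCC(O)C[C@@H]2O[C@@H]31 | intermediate |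
| 36 | CNP0288436.2 | CC(=O)O[C@H]1[C@@H]2[C@@H]3[C@@H](C[C@H]1C)[C@@H](C)CO[C@@]1(C)CCCC(=O)C[C@@H]2O[C@@H]31 | target |

**Step count**

Total step count: 18.
Longest linear sequence: 15 (steps 1–3 and 7–18).

**Steps most likely to fail**

1. **Step 8.** Iodonium ions at the other four alkenes may be trapped, or closure by the hindered C2 hydroxyl may be too slow.
   - The fallback uses oxygen instead of iodine as the leaving group and places it by hydroxyl direction.
   - Setting out from 17, VO(acac)2/t-BuOOH should epoxidise only C9=C10, the one alkene allylic to a free hydroxyl, to give the bis-epoxide diol F1.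
   - Ti(OiPr)4 in CH2Cl2 then promotes 6-endo opening at C9, the carbon remote from the carbinol as is usual for 2,3-epoxy alcohols, by the C2 hydroxyl. This gives the oxane diol F2.
   - MsCl/Et3N sulfonylates only the secondary equatorial C10 hydroxyl to give the mesylate F3.
   - KN(SiMe3)2 triggers the same 1,2-shift and the route is rejoined at 20.

2. **Step 11.** Facial selectivity in the enolate protonation may be poor, or C12 may epimerise before reduction.
   - The fallback delivers the methyl carbon from the C11 oxygen, so that it must end up cis to it.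
   - Setting out from 20, the kinetic lithium enolate is dehydrogenated with N-tert-butylbenzenesulfinimidoyl chloride to give the C12=C13 enone F4.
   - NaBH4/CeCl3 reduces it 1,2 from the convex face to the allylic alcohol F5.
   - BrCH2SiMe2Cl/Et3N gives the bromomethylsilyl ether F6.
   - Bu3SnH/AIBN closes the oxasilolane F7 by 5-exo radical cyclisation onto C12.
   - n-Bu4NF in DMF protodesilylates it to 27, which is carried through the warm phase of step 12 to 28.

3. **Step 15.** Facial selectivity of the borane at the freely rotating isopropenyl group may be poor.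
   - The fallback relies on cyclic stereocontrol.
   - Setting out from 30, ene-type chlorination with Ca(OCl)2/CO2 in CH2Cl2–H2O gives the allylic chloride F8.
   - AgOTf with 2,6-di-tert-butylpyridine lets the C3 hydroxyl close the methylidene oxepane F9.
   - The hydrogenation of step 17 then also saturates C15=CH2 from the oxepane face that carries H14, opposite to C13. This gives the 15R methyl group and rejoins the route at 35.

**Further compounds**

F1 | step 8 | bis-epoxide diol (trans-C9/C10 oxirane) | O[C@]1([C@H]2O[C@@H]2CC(OCc3ccccc3)C=C)CC[C@@H](C(C)=C)[C@@H]1[C@H](O)[C@@]4(CC=C)CO4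
F2 | step 8 | oxane diol (equatorial 10-OH, axial 11-OH) | O[C@]12CC[C@@H](C(C)=C)[C@@H]1[C@@H]([C@@]3(CC=C)CO3)O[C@@H](CC(OCc3ccccc3)C=C)[C@@H]2O
F3 | step 8 | C10 mesylate | O[C@]12CC[C@@H](C(C)=C)[C@@H]1[C@@H]([C@@]3(CC=C)CO3)O[C@@H](CC(OCc3ccccc3)C=C)[C@@H]2OS(C)(=O)=O
F4 | step 11 | C12=C13 enone | O=C1[C@@H]2[C@H]([C@@H](C=C1)C(C)=C)[C@H](O[C@H]2CC(OCc3ccccc3)C=C)[C@@]4(CC=C)CO4
F5 | step 11 | (11R)-allylic alcohol | O[C@H]1[C@@H]2[C@H]([C@@H](C=C1)C(C)=C)[C@H](O[C@H]2CC(OCc3ccccc3)C=C)[C@@]4(CC=C)CO4
F6 | step 11 | bromomethyl(dimethyl)silyl ether | BrC[Si](C)(C)O[C@H]1[C@@H]2[C@H]([C@@H](C=C1)C(C)=C)[C@H](O[C@H]2CC(OCc3ccccc3)C=C)[C@@]4(CC=C)CO4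
F7 | step 11 | cis-fused oxasilolane | C[Si]1(C)O[C@H]2[C@@H]3[C@H]([C@@H](C[C@H]2C1)C(C)=C)[C@H](O[C@H]3CC(OCc4ccccc4)C=C)[C@@]5(CC=C)CO5
F8 | step 15 | allylic chloride | CC(=O)O[C@H]1[C@@H]2[C@H]([C@@H](C[C@H]1C)C(=C)CCl)[C@@H]3O[C@H]2CC(OCc4ccccc4)/C=C\C[C@]3(C)O
F9 | step 15 | 15-methylidene oxepane | CC(=O)O[C@H]1[C@@H]2[C@@H]3[C@@H](C[C@H]1C)C(=C)CO[C@@]1(C)C/C=C\C(OCc4ccccc4)C[C@@H]2O[C@@H]31
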